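A small extra charge of E, 0.0410 M, stands between the dusk run and the midnight run: both hold 0.085 M of Q at 80 °C, and J differs too, 4.25 mM against 6.3 mM.

| setting | midnight | spring | dusk | theta | zeta | alpha | delta | eta |
|---|---|---|---|---|---|---|---|---|
| Q | 0.085 M | 0.085 M | 0.085 M | 0.085 M | 0.040 M | 0.085 M | 0.060 M | 0.085 M |
| E | 0.102 M | 0.102 M | 0.061 M | 0.102 M | 0.102 M | 0.0300 M | 0.200 M | 0.0600 M |
| J | 6.3 mM | 18 mM | 4.25 mM | 4.25 mM | 4.25 mM | 4.25 mM | 4.25 mM | 12.0 mM |
| temperature | 80 °C | 102 °C | 80 °C | 110 °C | 110 °C | 70 °C | 90 °C | 110 °C |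
| remark | run made earlier | run made earlier | run made earlier |  |  |  |  |  |
| time |  |  |  | 30 min | 30 min | 30 min | 30 min | 30 min |

| run | time / min | X / % | Q / % |
|---|---|---|---|
| midnight | 6.00 | 18 | 34 |
| midnight | 20.0 | 42 | 6 |
| midnight | 40.0 | 46 | 0 |
| midnight | 60.0 | 51 | 0 |
| spring | 1.33 | 22 | 41 |
| spring | 2.50 | 34 | 21 |
| spring | 4.00 | 41 | 12 |
| spring | 8.00 | 50 | 2 |
| spring | 15.0 | 50 | 0 |
| dusk | 12.0 | 16 | 36 |
| dusk | 25.0 | 21 | 17 |
| dusk | 40.0 | 22 | 10 |
| dusk | 50.0 | 25 | 10 |
| dusk | 60.0 | 25 | 6 |

(standard deviation of a reading: 2 percentage points)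

- all flasks from highest to lowest amount of X, in percent of the Q charged, at 30 min (theta / zeta / alpha / delta / eta)
- the same order at 3.0 min (theta / zeta / alpha / delta / eta)
- the amount of X, in percent of the Q charged of the flask you put first, at 30 min
- the amount of X, in percent of the Q charged of the flask you put last, at 30 min

1. I compare the last readings. Midnight at 60.0 min has Q at 0% and X at 51%; dusk at 60.0 min has Q at 6% and X at 25%.

2. I follow the extra E and credit it with the gap in X, 26 percentage points of the Q charged, setting the difference in J aside. I name the E price: extra E charged, divided by the extra X found, both molar, 1.86. This is a reading, with a scatter of 2 points on each X, and I count it as about two E per X.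

3. At that price the whole of Q as X would cost 0.158 M of E, more than either run was charged, so I read E as the limiting reagent of both runs. My rule, for a flask at rest, with temperature and J set aside: X equals midnight's X, less the shortfall in equivalents of E per Q, divided by the price. Midnight has 1.20 equivalents. The rule reaches the whole of Q at 2.11 equivalents.

4. Theta has midnight's equivalents, so I expect about 51%. Eta gets 24.4% and alpha 5.34%, though alpha at 70 °C may stay under that at 30 min. Zeta with 2.55 and delta with 3.33 equivalents stand past the crossing, so my rule sets no cap by E on them. I put delta first at 30 min, then zeta, theta, eta, alpha, with delta's X well above midnight's. The rule speaks of rest, so it gives me nothing for 3.0 min.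

5. The forecast sets zeta > theta > delta > eta > alpha at 30 min and zeta > theta > delta > eta > alpha at 3.0 min, with 50% first (46% to 54%) and 7% last (3% to 14%), saying of the leaders “their order is nearly a tie”, and there we part, for I set no ceiling near 50%.

6. The flasks give delta > zeta > theta > eta > alpha at 30 min and zeta > delta > theta > eta > alpha at 3.0 min, with X at 84.8% in delta and 4.64% in alpha.

    Q + E → L + D (k = 0.215 M⁻¹ s⁻¹, Ea = 69.0 kJ mol⁻¹)
    E + L → X + D (k = 0.370 M⁻¹ s⁻¹, Ea = 83.0 kJ mol⁻¹)
    L + J → G (k = 0.0276 M⁻¹ s⁻¹, Ea = 84.0 kJ mol⁻¹)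
    Q + D → Z (k = 0.137 M⁻¹ s⁻¹, Ea = 65.0 kJ mol⁻¹)
    (constants at 110 °C)

7. Delta has come to rest: Q reads 0% at 30.0 min, and at 300 min X still stands at 84.8% with E at 49.1% of its charge. At my price, delta's X takes 47.2% of the E charged. In eta, with E at 0%, X holds at 24.3% against my 24.4%, and reads 24.3% at 300 min. Alpha still moves: between 30.0 min and 300 min its E falls from 9.58% to 0%, and its X, which my rule puts at 5.34%, climbs from 4.64% to 5.76%.

The earlier runs and the new flask come from a simulation with constants of no real substance, and the scatter is random.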